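## Retrosynthetic overview
1. The tetralin ring is formed last. It comes from a five-to-six ring expansion: a cationic 1,2-shift of the benzylic carbon C7' in a spiro[4.5]decadienone (dienone–phenol type).
2. The spiro cyclopentane is formed first. The ring A phenolate attacks, at its ipso carbon, the ring B para-quinone methide, which is made by two-electron oxidation of a C2-symmetric (R,R)-dibenzylbutanediol.
3. The diol comes from hydride removal of two oxazolidinone auxiliaries from an (R,R)-2,3-dibenzylsuccinyl bis-imide.
4. The C7–C8 and C7'–C8' bonds and both stereocentres come from a twofold titanium-enolate addition of a succinyl bis-imide to a syringyl quinone methide.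
5. The building blocks are p-cresol (threefold bromination, then methoxide/copper) and succinyl chloride.

Assumption: (R)-4-benzyl-2-oxazolidinone serves as a recoverable chiral auxiliary (a reagent), and none of its atoms remains in the target.

Numbering: lignan numbering is used. Ring A with C7–C9 is the unit that becomes the fused ring. Ring B with C7'–C9' is the unit that becomes the pendant aryl group.

## Route

**Step 1**
Reactants: 1 4-methylphenol (p-cresol)
Product: 3 2,6-dibromo-4-(bromomethyl)phenol, via 2,6-dibromo-4-methylphenol 2 (not isolated)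
Conditions: Br2 (2.0 equiv), 1,2-dichlorobenzene, 35 °C; then Br2 (1.0 equiv, slow), 150 °C, HBr vented
Reagents that add atoms: bromine, BrBr
Why: Electrophilic aromatic bromination fills both positions ortho to OH at low temperature, and the third equivalent then substitutes the methyl group of the blocked, deactivated ring at high temperature (thermal side-chain bromination, the first part of the technical p-cresol to 3,5-dibromo-4-hydroxybenzaldehyde process).

**Step 2**
Reactants: 3 2,6-dibromo-4-(bromomethyl)phenol
Product: 5 2,6-dimethoxy-4-(methoxymethyl)phenol, via 2,6-dibromo-4-(methoxymethyl)phenol 4 (not isolated)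
Conditions: NaOMe (8 equiv), MeOH, rt; then CuCl (15 mol%), DMF, 110 °C, sealed; neutralise with aq. NH4Cl
Reagents that add atoms: sodium methoxide, C[O-].[Na+]
Why: The para-hydroxybenzyl bromide is solvolysed by methoxide at room temperature, and both aryl bromides are then exchanged in a copper-catalysed Ullmann-type methoxylation, the technical reaction used on 2,6-dibromo-4-alkylphenols.

**Step 3**
Reactants: 6 succinyl chloride
Product: 7 1,4-bis[(4R)-4-benzyl-2-oxo-1,3-oxazolidin-3-yl]butane-1,4-dione
Conditions: (R)-4-benzyl-2-oxazolidinone (2.05 equiv), n-BuLi (2.05 equiv), THF, −78 °C; then 6, −78 °C to rt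
Reagents that add atoms: (R)-4-benzyl-2-oxazolidinone, O=C1N[C@H](Cc2ccccc2)CO1
Why: Standard N-acylation of a lithiated Evans oxazolidinone by an acid chloride, run at both ends, with the two auxiliary stereocentres coming from the reagent.

**Step 4**
Reactants: 7 succinyl bis-imide; 5 2,6-dimethoxy-4-(methoxymethyl)phenol (2.3 equiv)
Product: 10 (2R,3R)-1,4-bis[(4R)-4-benzyl-2-oxo-1,3-oxazolidin-3-yl]-2,3-bis(4-hydroxy-3,5-dimethoxybenzyl)butane-1,4-dione, via syringyl quinone methide 8 (not isolated), via mono-benzylated bis-imide 9 (not isolated)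
Conditions: 7, TiCl4 (2.2 equiv), i-Pr2NEt (2.4 equiv), CH2Cl2, −78 to 0 °C; then 5 premixed with TiCl4 (2.4 equiv) and i-Pr2NEt (2.4 equiv), −78 to 0 °C; aq. NH4Cl
Reagents that add atoms: none
Why: Proposed new method: soft enolisation gives the chelated Z titanium enolate of each imide in turn, TiCl4 ionises the para-hydroxybenzyl methyl ether 5 (held as its titanium phenoxide) to Lewis-acid-bound quinone methide 8, and 1,6-addition takes place on the enolate face away from the auxiliary benzyl group, so each (R)-auxiliary sets its own alpha carbon as R and the branched product is not re-enolised (allylic strain); the closest known reaction types are Evans alkylation of TiCl4/amine enolates with SN1-active electrophiles and 1,6-conjugate addition to para-quinone methides, not yet shown twofold on a succinyl bis-imide or with a free-phenol quinone methide precursor.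

**Step 5**
Reactants: 10 dibenzylated bis-imide
Product: 11 (2R,3R)-2,3-bis(4-hydroxy-3,5-dimethoxybenzyl)butane-1,4-diol
Conditions: LiBH4 (6 equiv), MeOH (6 equiv), THF, 0 °C to rt; aq. NH4Cl
Reagents that add atoms: none
Why: Reductive cleavage of Evans imides with LiBH4 turns both exocyclic carbonyls into CH2OH, reduces any butyrolactone formed on the way, costs only extra hydride at the phenols, and leaves both stereocentres untouched while releasing the auxiliary.

**Step 6**
Reactants: 11 (2R,3R)-dibenzylbutanediol
Product: 14 (6R,7R,8S)-lyoniresinol, via ring B quinone methide 12 (not isolated), via spiro[4.5]decadienone 13 (not isolated)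
Conditions: Ag2O (1.05 equiv), Cs2CO3 (20 mol%), MeCN, 0 °C, dark; filter through Celite; then TFA/CH2Cl2 1:9, 0 °C to rt; NaHCO3, MeOH work-up
Reagents that add atoms: none
Why: Proposed new method: monovalent silver removes two electrons and two protons from one of the two equivalent syringyl units to give para-quinone methide 12, catalytic base converts the other syringol into its phenolate, whose only activated carbon is the alkyl-bearing para (ipso) position, so a 5-exo 1,6-addition closes cyclopentane 13 with the aryl group anti to the neighbouring CH2OH, and TFA then protonates the dienone and drives a cationic 1,2-shift of the aryl-stabilised benzylic carbon C7' from the spiro centre to the adjacent ring carbon with retention (five-to-six ring expansion, then rearomatisation), which fixes C8 of the tetralin as S and trans to C7; any material trapped on oxygen re-ionises in TFA and ends in the same product; the closest known reaction types are phenolate ipso participation giving spiro[4.5]decadienones, 1,6-addition to para-quinone methides and the dienone–phenol rearrangement, never yet run as one oxidative relay on an unprotected seco-lignan.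

## Compound list
1 | 4-methylphenol (p-cresol) | Cc1ccc(O)cc1 | starting material
2 | 2,6-dibromo-4-methylphenol | Cc1cc(Br)c(O)c(Br)c1 | intermediate
3 | 2,6-dibromo-4-(bromomethyl)phenol | BrCc1cc(Br)c(O)c(Br)c1 | intermediate
4 | 2,6-dibromo-4-(methoxymethyl)phenol | COCc1cc(Br)c(O)c(Br)c1 | intermediate
5 | 2,6-dimethoxy-4-(methoxymethyl)phenol | COCc1cc(OC)c(O)c(OC)c1 | intermediate
6 | succinyl chloride (butanedioyl dichloride) | O=C(Cl)CCC(=O)Cl | starting material
7 | 1,4-bis[(4R)-4-benzyl-2-oxo-1,3-oxazolidin-3-yl]butane-1,4-dione | O=C(CCC(=O)N1[C@H](Cc2ccccc2)COC1=O)N1[C@H](Cc2ccccc2)COC1=O | intermediate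
8 | 2,6-dimethoxy-4-methylidenecyclohexa-2,5-dien-1-one (syringyl quinone methide, formed titanium-bound) | C=C1C=C(OC)C(=O)C(OC)=C1 | intermediate
9 | (2R)-1,4-bis[(4R)-4-benzyl-2-oxo-1,3-oxazolidin-3-yl]-2-(4-hydroxy-3,5-dimethoxybenzyl)butane-1,4-dione | O=C([C@H](Cc1cc(OC)c(O)c(OC)c1)CC(=O)N1[C@H](Cc2ccccc2)COC1=O)N1[C@H](Cc2ccccc2)COC1=O | intermediate
10 | (2R,3R)-1,4-bis[(4R)-4-benzyl-2-oxo-1,3-oxazolidin-3-yl]-2,3-bis(4-hydroxy-3,5-dimethoxybenzyl)butane-1,4-dione | O=C([C@H](Cc1cc(OC)c(O)c(OC)c1)[C@@H](Cc1cc(OC)c(O)c(OC)c1)C(=O)N1[C@H](Cc2ccccc2)COC1=O)N1[C@H](Cc2ccccc2)COC1=O | intermediate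
11 | (2R,3R)-2,3-bis(4-hydroxy-3,5-dimethoxybenzyl)butane-1,4-diol ((8R,8'R)-5,5'-dimethoxysecoisolariciresinol) | OC[C@H](Cc1cc(OC)c(O)c(OC)c1)[C@@H](Cc1cc(OC)c(O)c(OC)c1)CO | intermediate
12 | 4-[(2R,3R)-4-hydroxy-2-(hydroxymethyl)-3-(4-hydroxy-3,5-dimethoxybenzyl)butylidene]-2,6-dimethoxycyclohexa-2,5-dien-1-one | OC[C@H](Cc1cc(OC)c(O)c(OC)c1)[C@@H](C=C1C=C(OC)C(=O)C(OC)=C1)CO | intermediate
13 | (1S,2R,3R)-1-(4-hydroxy-3,5-dimethoxyphenyl)-2,3-bis(hydroxymethyl)-7,9-dimethoxyspiro[4.5]deca-6,9-dien-8-one | COC1=CC2(C=C(OC)C1=O)C[C@@H](CO)[C@H](CO)[C@H]2c1cc(OC)c(O)c(OC)c1 | intermediate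
14 | (6R,7R,8S)-8-(4-hydroxy-3,5-dimethoxyphenyl)-6,7-bis(hydroxymethyl)-1,3-dimethoxy-5,6,7,8-tetrahydronaphthalen-2-ol (lyoniresinol) | COc1cc([C@H]2c3c(cc(OC)c(O)c3OC)C[C@@H](CO)[C@@H]2CO)cc(OC)c1O | target

## Step count and risks
Total step count: 6. Longest linear sequence: 5 (steps 1, 2, 4, 5, 6).

Three steps most likely to fail:

**Step 6 (new).**
- Risks: a second oxidation to the bis-quinone methide (furofuran by-product), trapping of 12 by the C9 hydroxyl before the ipso closure, and base-induced tautomerisation of 12 to the styrene.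
- Fallback: it sets out from 11 and comes back at 14. Oxidise 11 with DDQ (1.0 equiv) in dioxane without base, so that 12 is captured deliberately by the C9 hydroxyl, and isolate (2S,3R,4R)-5,5'-dimethoxylariciresinol F1. Then close the tetralin by direct acid-catalysed Friedel–Crafts alkylation (HCl in MeOH or TFA in CH2Cl2) at the ring A position para to a methoxy group. This is the established lariciresinol to cyclolariciresinol conversion, it involves no spirodienone, and it costs one extra step.

**Step 4 (new).**
- Risks: slow second enolisation, oxidation of a bis-enolate to the fumaroyl bis-imide by tetravalent titanium, and Friedel–Crafts self-condensation of 8.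
- Fallback: it sets out from 5 and 7 and comes back at 11, using classical SN2 alkylation of alkali enolates.
  - Acylate 5 (PivCl, Et3N, DMAP) to 2,6-dimethoxy-4-(methoxymethyl)phenyl pivalate F2.
  - Exchange the benzylic ether with AcBr and ZnBr2 (5 mol%) in CH2Cl2 to give 4-(bromomethyl)-2,6-dimethoxyphenyl pivalate F3.
  - Alkylate 7 (NaHMDS, THF, −78 °C, F3) to the mono-benzylated pivalate bis-imide F4, then repeat the same Evans alkylation to reach the (2R,3R)-dibenzylated pivalate bis-imide F5.
  - Treat F5 with LiAlH4 (THF, 0 °C), which cleaves both imides and both pivalates to give 11.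
  - This costs three extra steps.

**Step 1.**
- Risk: a mixture of benzyl and benzal bromide in the side-chain bromination.
- Fallback: it sets out from 2 and comes back at 5. Stop after two equivalents of Br2 and isolate 2. Run the technical NaOMe/CuCl methoxylation to 2,6-dimethoxy-4-methylphenol F6. Then install the benzylic ether by oxidation instead of halogenation, using DDQ (1.0 equiv) in MeOH at rt (oxidative benzylic methoxylation through the quinone methide), which gives 5. This costs one extra step.

## Further compounds
F1 | step 6 | (2S,3R,4R)-2-(4-hydroxy-3,5-dimethoxyphenyl)-4-(4-hydroxy-3,5-dimethoxybenzyl)-3-(hydroxymethyl)tetrahydrofuran (5,5'-dimethoxylariciresinol) | OC[C@H]1[C@@H](Cc2cc(OC)c(O)c(OC)c2)CO[C@@H]1c1cc(OC)c(O)c(OC)c1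
F2 | step 4 | 2,6-dimethoxy-4-(methoxymethyl)phenyl pivalate | COCc1cc(OC)c(OC(=O)C(C)(C)C)c(OC)c1
F3 | step 4 | 4-(bromomethyl)-2,6-dimethoxyphenyl pivalate | BrCc1cc(OC)c(OC(=O)C(C)(C)C)c(OC)c1
F4 | step 4 | (2R)-mono-benzylated pivalate bis-imide | O=C([C@H](Cc1cc(OC)c(OC(=O)C(C)(C)C)c(OC)c1)CC(=O)N1[C@H](Cc2ccccc2)COC1=O)N1[C@H](Cc2ccccc2)COC1=O
F5 | step 4 | (2R,3R)-dibenzylated pivalate bis-imide | O=C([C@H](Cc1cc(OC)c(OC(=O)C(C)(C)C)c(OC)c1)[C@@H](Cc1cc(OC)c(OC(=O)C(C)(C)C)c(OC)c1)C(=O)N1[C@H](Cc2ccccc2)COC1=O)N1[C@H](Cc2ccccc2)COC1=O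
F6 | step 1 | 2,6-dimethoxy-4-methylphenol | Cc1cc(OC)c(O)c(OC)c1
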